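**Retrosynthetic overview**
1. Target ⇐ bis-TBDPS ether 29 by desilylation; the C9 acetate and C8 (S)-2-methylbutanoate are put on late; the ten-membered ring comes from ring-closing metathesis that forms C4=C5 in seco-diene 26.
2. 26 ⇐ Barbier allylation (C7–C8 bond) of aldehyde 23 (fragment 2) with bromolactone 8 (fragment 1); this sets C7 and C8 and delivers the α-methylene lactone directly.
3. Fragment 1 ⇐ ring-closing metathesis of a dienyl 2-(bromomethyl)acrylate; C6 comes from a Sharpless kinetic resolution.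
4. Fragment 2 ⇐ allyl–allyl coupling of two C4 pieces; the C1=C10 geometry comes from Red-Al/iodine on a butynediol ether, C9 from asymmetric transfer hydrogenation of an α-keto ester.
5. Ring order: the five-membered lactone first (step 6), the ten-membered carbocycle last (step 19).

Convention assumed: germacrane numbering (lactone C12(=O)–O–C6, C7 ring fusion, C8 methylbutanoate, C9 acetate, C10/C14, C1–C3, C4/C15, C5, C11=C13); the target is (6R,7S,8R,9S), both ring alkenes ring-cis, ester side chain (S); TBDPS = tert-butyldiphenylsilyl, TES = triethylsilyl.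

**Fragment 1 (bromolactone 8)**

Step 1
Reactants: 1 (E)-but-2-enal
Product: 2 rac-(4E)-hexa-1,4-dien-3-ol
Conditions: CH2=CHMgBr, THF, −78 → 0 °C; then H2O
Reagents that add atoms: vinylmagnesium bromide, C=C[Mg]Br
Why: Grignard addition of the hard vinyl nucleophile occurs 1,2 on the enal and gives the racemic bis-allylic carbinol that is resolved in step 2.

Step 2
Reactants: 2 rac-(4E)-hexa-1,4-dien-3-ol
Product: 3 (3S,4E)-hexa-1,4-dien-3-ol
Conditions: Ti(OiPr)4 (10 mol%), D-(−)-diisopropyl tartrate (15 mol%), t-BuOOH (0.6 equiv), 4 Å MS, CH2Cl2, −20 °C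
Reagents that add atoms: none
Why: Sharpless kinetic resolution epoxidises the (R)-alcohol quickly at its electron-richer propenyl group and leaves the (S)-alcohol (≥98% ee at about 55–60% conversion), which fixes the future C6.

Step 3
Reactants: 4 diethyl 2,2-bis(hydroxymethyl)propanedioate
Product: 5 2-(bromomethyl)prop-2-enoic acid
Conditions: 48% aq HBr, 85–90 °C
Reagents that add atoms: hydrogen bromide, Br
Why: Ester hydrolysis, bromide substitution and dehydrative decarboxylation in hot HBr are the standard preparative route to this acid from the cheap malonate (substitution–decarboxylative elimination).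

Step 4
Reactants: 5 2-(bromomethyl)prop-2-enoic acid
Product: 6 2-(bromomethyl)prop-2-enoyl chloride
Conditions: (COCl)2, cat. DMF, CH2Cl2, 0 °C → rt
Reagents that add atoms: oxalyl chloride, ClC(=O)C(=O)Cl
Why: Vilsmeier-type acid chloride formation is neutral and leaves the allylic bromide untouched.

Step 5
Reactants: 3 (3S,4E)-hexa-1,4-dien-3-ol; 6 2-(bromomethyl)prop-2-enoyl chloride
Product: 7 (3S,4E)-hexa-1,4-dien-3-yl 2-(bromomethyl)prop-2-enoate
Conditions: 2,6-lutidine, CH2Cl2, −30 → 0 °C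
Reagents that add atoms: none
Why: O-acylation with a hindered, non-nucleophilic base avoids attack on the allylic bromide and does not touch the carbinol C–O bond, so the stereocentre is retained.

Step 6
Reactants: 7 (3S,4E)-hexa-1,4-dien-3-yl 2-(bromomethyl)prop-2-enoate
Product: 8 (5R)-3-(bromomethyl)-5-[(1E)-prop-1-en-1-yl]furan-2(5H)-one
Conditions: second-generation Grubbs catalyst (5 mol%), CH2Cl2 (5 mM), 40 °C
Reagents that add atoms: none
Why: Ring-closing metathesis starts at the terminal vinyl group and closes onto the acrylate methylidene to give the butenolide, while the slower-initiating propenyl group stays as the C6 substituent.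

**Fragment 2 (aldehyde 23)**

Step 7
Reactants: 9 but-2-yne-1,4-diol
Product: 10 4-(TBDPS-oxy)but-2-yn-1-ol
Conditions: NaH (1 equiv), TBDPSCl (1 equiv), diol (3 equiv), THF, 0 °C → rt
Reagents that add atoms: tert-butyl(chloro)diphenylsilane, CC(C)(C)[Si](Cl)(c1ccccc1)c1ccccc1
Why: O-silylation of the mono-alkoxide with the diol in excess gives the mono ether statistically.

Step 8
Reactants: 10 4-(TBDPS-oxy)but-2-yn-1-ol
Product: 12 (2Z)-4-(TBDPS-oxy)-3-iodobut-2-en-1-ol, via cyclic alkenylalanate 11 (not isolated)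
Conditions: NaAlH2(OCH2CH2OCH3)2, THF, 0 °C; then I2, −78 → 0 °C
Reagents that add atoms: iodine, II
Why: Hydroxyl-directed trans-hydroalumination puts aluminium on the distal alkyne carbon and iodinolysis with retention gives the (Z)-iodoalkene, which fixes the C1=C10 geometry.

Step 9
Reactants: 12 (2Z)-4-(TBDPS-oxy)-3-iodobut-2-en-1-ol
Product: 13 [(2Z)-4-bromo-2-iodobut-2-en-1-yl]oxy-TBDPS
Conditions: CBr4, PPh3, CH2Cl2, 0 °C
Reagents that add atoms: tetrabromomethane, BrC(Br)(Br)Br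
Why: Appel bromination converts the primary allylic alcohol into the bromide under neutral conditions without touching the alkenyl iodide or the alkene geometry.

Step 10
Reactants: 14 2-methylidenepropane-1,3-diol
Product: 15 2-[(TBDPS-oxy)methyl]prop-2-en-1-ol
Conditions: NaH (1 equiv), TBDPSCl (1 equiv), diol (3 equiv), THF, 0 °C → rt
Reagents that add atoms: tert-butyl(chloro)diphenylsilane, CC(C)(C)[Si](Cl)(c1ccccc1)c1ccccc1
Why: Statistical mono-O-silylation of the symmetric diol, as in step 7.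

Step 11
Reactants: 15 2-[(TBDPS-oxy)methyl]prop-2-en-1-ol
Product: 16 [2-(chloromethyl)prop-2-en-1-yl]oxy-TBDPS
Conditions: PPh3, CCl4, CH2Cl2, 40 °C
Reagents that add atoms: tetrachloromethane, ClC(Cl)(Cl)Cl
Why: Appel chlorination gives the allylic chloride, and the symmetric allyl unit makes any allylic transposition degenerate.

Step 12
Reactants: 16 [2-(chloromethyl)prop-2-en-1-yl]oxy-TBDPS; 13 [(2Z)-4-bromo-2-iodobut-2-en-1-yl]oxy-TBDPS
Product: 18 (2Z)-1,7-bis(TBDPS-oxy)-2-iodo-6-methylidenehept-2-ene, via allylmagnesium chloride 17 (not isolated)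
Conditions: Mg turnings, THF, 0 °C; then 13, THF, −78 → 0 °C
Reagents that add atoms: none
Why: Allyl–allyl Grignard cross-coupling forms C2–C3 by SN2 at the primary bromide; the nucleophile has equivalent ends and the iodine-bearing carbon is too hindered for allylic transposition.

Step 13
Reactants: 18 (2Z)-1,7-bis(TBDPS-oxy)-2-iodo-6-methylidenehept-2-ene
Product: 20 methyl (3Z)-8-(TBDPS-oxy)-3-[(TBDPS-oxy)methyl]-7-methylidene-2-oxooct-3-enoate, via alkenyllithium 19 (not isolated)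
Conditions: t-BuLi (2.1 equiv), Et2O, −78 °C; cannulate into (CO2Me)2 (3 equiv), THF, −78 °C
Reagents that add atoms: dimethyl oxalate, COC(=O)C(=O)OC
Why: Iodine–lithium exchange keeps the alkene geometry and acylation by excess oxalate at −78 °C (inverse addition) stops at the α-keto ester.

Step 14
Reactants: 20 methyl (3Z)-8-(TBDPS-oxy)-3-[(TBDPS-oxy)methyl]-7-methylidene-2-oxooct-3-enoate
Product: 21 methyl (2S,3Z)-8-(TBDPS-oxy)-3-[(TBDPS-oxy)methyl]-2-hydroxy-7-methylideneoct-3-enoate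
Conditions: the appropriate RuCl(p-cymene)(TsDPEN) enantiomer (2 mol%), HCO2H/Et3N (5:2), CH2Cl2, 25 °C
Reagents that add atoms: none
Why: Noyori asymmetric transfer hydrogenation reduces the activated ketone only, and with the alkenyl group in the role of the aryl group the catalyst of the appropriate handedness is expected to give the (S)-carbinol (C9), by analogy with aryl glyoxylates.

Step 15
Reactants: 21 methyl (2S,3Z)-8-(TBDPS-oxy)-3-[(TBDPS-oxy)methyl]-2-hydroxy-7-methylideneoct-3-enoate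
Product: 22 methyl (2S,3Z)-8-(TBDPS-oxy)-3-[(TBDPS-oxy)methyl]-7-methylidene-2-(TES-oxy)oct-3-enoate
Conditions: Et3SiOTf, 2,6-lutidine, CH2Cl2, −78 °C
Reagents that add atoms: triethylsilyl trifluoromethanesulfonate, CC[Si](CC)(CC)OS(=O)(=O)C(F)(F)F
Why: Silylation gives a bulky, non-chelating ether that can later be removed in the presence of the two TBDPS ethers.

Step 16
Reactants: 22 methyl (2S,3Z)-8-(TBDPS-oxy)-3-[(TBDPS-oxy)methyl]-7-methylidene-2-(TES-oxy)oct-3-enoate
Product: 23 (2S,3Z)-8-(TBDPS-oxy)-3-[(TBDPS-oxy)methyl]-7-methylidene-2-(TES-oxy)oct-3-enal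
Conditions: i-Bu2AlH (1.2 equiv), CH2Cl2, −78 °C; aq Rochelle salt
Reagents that add atoms: none
Why: Partial reduction of an α-silyloxy ester stops at the aldehyde because the tetrahedral aluminium acetal survives at −78 °C; the aldehyde is used at once to avoid epimerisation.

**Union and endgame**

Step 17
Reactants: 8 (5R)-3-(bromomethyl)-5-[(1E)-prop-1-en-1-yl]furan-2(5H)-one; 23 (2S,3Z)-8-(TBDPS-oxy)-3-[(TBDPS-oxy)methyl]-7-methylidene-2-(TES-oxy)oct-3-enal
Product: 25 (4R,5R)-4-[(1R,2S,3Z)-8-(TBDPS-oxy)-3-[(TBDPS-oxy)methyl]-1-hydroxy-7-methylidene-2-(TES-oxy)oct-3-en-1-yl]-3-methylidene-5-[(1E)-prop-1-en-1-yl]oxolan-2-one, via allylzinc bromide 24 (not isolated)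
Conditions: Zn dust, 8 (2 equiv), THF/sat. aq NH4Cl (3:1), 0 °C → rt
Reagents that add atoms: none
Why: In this Barbier allylation the ring-locked allylzinc attacks through C7 anti to the propenyl group (trans lactone) via a chair Zimmerman–Traxler transition state that sets C7/C8, and Felkin–Anh addition to the α-silyloxy aldehyde sets C8 anti to C9, all three preferences converging on one isomer.

Step 18
Reactants: 25 (the C8 alcohol from step 17)
Product: 26 (1R,2S,3Z)-8-(TBDPS-oxy)-3-[(TBDPS-oxy)methyl]-7-methylidene-1-{(2R,3S)-4-methylidene-5-oxo-2-[(1E)-prop-1-en-1-yl]oxolan-3-yl}-2-(TES-oxy)oct-3-en-1-yl (2S)-2-methylbutanoate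
Conditions: (S)-2-methylbutanoic anhydride, DMAP, pyridine, CH2Cl2, 25 °C
Reagents that add atoms: (S)-2-methylbutanoic anhydride, CC[C@H](C)C(=O)OC(=O)[C@@H](C)CC
Why: DMAP-catalysed acylation with the preformed anhydride esterifies the hindered C8 hydroxyl without a ketene pathway, so the side-chain stereocentre is not scrambled.

Step 19
Reactants: 26 (the seco-diene ester from step 18)
Product: 27 (3aS,4R,5S,6Z,10E,11aR)-6,10-bis[(TBDPS-oxy)methyl]-3-methylidene-2-oxo-5-(TES-oxy)-2,3,3a,4,5,8,9,11a-octahydrocyclodeca[b]furan-4-yl (2S)-2-methylbutanoate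
Conditions: second-generation Hoveyda–Grubbs catalyst (10 mol%), 1,4-benzoquinone (20 mol%), toluene (1 mM), 80 °C
Reagents that add atoms: none
Why: Ring-closing metathesis between the C6 propenyl group and the unhindered C4 methylidene, with loss of propene, closes the ten-membered ring, and the existing cis C1=C10 alkene together with ring strain should impose the ring-cis geometry at the new C4=C5 bond.

Step 20
Reactants: 27 (the TES-protected macrocycle)
Product: 28 (3aS,4R,5S,6Z,10E,11aR)-6,10-bis[(TBDPS-oxy)methyl]-5-hydroxy-3-methylidene-2-oxo-2,3,3a,4,5,8,9,11a-octahydrocyclodeca[b]furan-4-yl (2S)-2-methylbutanoate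
Conditions: PPTS (cat.), MeOH/CH2Cl2, 0 °C → rt
Reagents that add atoms: none
Why: Mild acid-catalysed methanolysis cleaves the secondary TES ether while the primary TBDPS ethers and the esters survive, and acyl migration is slow under acid.

Step 21
Reactants: 28 (the C9 alcohol)
Product: 29 (3aS,4R,5S,6Z,10E,11aR)-5-(acetyloxy)-6,10-bis[(TBDPS-oxy)methyl]-3-methylidene-2-oxo-2,3,3a,4,5,8,9,11a-octahydrocyclodeca[b]furan-4-yl (2S)-2-methylbutanoate
Conditions: Ac2O, pyridine, DMAP (cat.), CH2Cl2, 0 °C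
Reagents that add atoms: acetic anhydride, CC(=O)OC(C)=O
Why: Fast DMAP-catalysed acetylation caps the C9 hydroxyl before the neighbouring ester can migrate.

Step 22
Reactants: 29 (the bis-TBDPS acetate)
Product: 30 (3aS,4R,5S,6Z,10E,11aR)-5-(acetyloxy)-6,10-bis(hydroxymethyl)-3-methylidene-2-oxo-2,3,3a,4,5,8,9,11a-octahydrocyclodeca[b]furan-4-yl (2S)-2-methylbutanoate (CNP0207247.12)
Conditions: HF·pyridine, pyridine, THF, 0 °C → rt
Reagents that add atoms: none
Why: Buffered acidic fluoride desilylation frees both primary allylic alcohols without base, so the acetate, the methylbutanoate and the α-methylene lactone are left alone.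

**Compound list**
1 | (E)-but-2-enal | C/C=C/C=O | starting material
2 | rac-(4E)-hexa-1,4-dien-3-ol | C=CC(O)/C=C/C | intermediate
3 | (3S,4E)-hexa-1,4-dien-3-ol | C=C[C@H](O)/C=C/C | intermediate
4 | diethyl 2,2-bis(hydroxymethyl)propanedioate | CCOC(=O)C(CO)(CO)C(=O)OCC | starting material
5 | 2-(bromomethyl)prop-2-enoic acid | C=C(CBr)C(=O)O | intermediate
6 | 2-(bromomethyl)prop-2-enoyl chloride | C=C(CBr)C(=O)Cl | intermediate
7 | (3S,4E)-hexa-1,4-dien-3-yl 2-(bromomethyl)prop-2-enoate | C=C[C@H](OC(=O)C(=C)CBr)/C=C/C | intermediate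
8 | (5R)-3-(bromomethyl)-5-[(1E)-prop-1-en-1-yl]furan-2(5H)-one (fragment 1) | O=C1O[C@H](/C=C/C)C=C1CBr | intermediate
9 | but-2-yne-1,4-diol | OCC#CCO | starting material
10 | 4-(TBDPS-oxy)but-2-yn-1-ol | OCC#CCO[Si](c1ccccc1)(c1ccccc1)C(C)(C)C | intermediate
11 | sodium cyclic alkenylalanate of 10 (O–Al–C chelate, two 2-methoxyethoxy groups on Al) | [Na+].COCCO[Al-]1(OCCOC)OCC=C1CO[Si](c2ccccc2)(c2ccccc2)C(C)(C)C | intermediate (not isolated)
12 | (2Z)-4-(TBDPS-oxy)-3-iodobut-2-en-1-ol | OC/C=C(\I)CO[Si](c1ccccc1)(c1ccccc1)C(C)(C)C | intermediate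
13 | [(2Z)-4-bromo-2-iodobut-2-en-1-yl]oxy-TBDPS | BrC/C=C(\I)CO[Si](c1ccccc1)(c1ccccc1)C(C)(C)C | intermediate
14 | 2-methylidenepropane-1,3-diol | C=C(CO)CO | starting material
15 | 2-[(TBDPS-oxy)methyl]prop-2-en-1-ol | C=C(CO)CO[Si](c1ccccc1)(c1ccccc1)C(C)(C)C | intermediate
16 | [2-(chloromethyl)prop-2-en-1-yl]oxy-TBDPS | C=C(CCl)CO[Si](c1ccccc1)(c1ccccc1)C(C)(C)C | intermediate
17 | {2-[(TBDPS-oxy)methyl]prop-2-en-1-yl}magnesium chloride | C=C(C[Mg]Cl)CO[Si](c1ccccc1)(c1ccccc1)C(C)(C)C | intermediate (not isolated)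
18 | (2Z)-1,7-bis(TBDPS-oxy)-2-iodo-6-methylidenehept-2-ene | C=C(CO[Si](c1ccccc1)(c1ccccc1)C(C)(C)C)CC/C=C(\I)CO[Si](c1ccccc1)(c1ccccc1)C(C)(C)C | intermediate
19 | alkenyllithium from 18 (Li in place of I, geometry retained) | C=C(CO[Si](c1ccccc1)(c1ccccc1)C(C)(C)C)CC/C=C(\[Li])CO[Si](c1ccccc1)(c1ccccc1)C(C)(C)C | intermediate (not isolated)
20 | methyl (3Z)-8-(TBDPS-oxy)-3-[(TBDPS-oxy)methyl]-7-methylidene-2-oxooct-3-enoate | COC(=O)C(=O)/C(CO[Si](c1ccccc1)(c1ccccc1)C(C)(C)C)=C\CCC(=C)CO[Si](c1ccccc1)(c1ccccc1)C(C)(C)C | intermediate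
21 | methyl (2S,3Z)-8-(TBDPS-oxy)-3-[(TBDPS-oxy)methyl]-2-hydroxy-7-methylideneoct-3-enoate | COC(=O)[C@@H](O)/C(CO[Si](c1ccccc1)(c1ccccc1)C(C)(C)C)=C\CCC(=C)CO[Si](c1ccccc1)(c1ccccc1)C(C)(C)C | intermediate
22 | methyl (2S,3Z)-8-(TBDPS-oxy)-3-[(TBDPS-oxy)methyl]-7-methylidene-2-(TES-oxy)oct-3-enoate | COC(=O)[C@@H](O[Si](CC)(CC)CC)/C(CO[Si](c1ccccc1)(c1ccccc1)C(C)(C)C)=C\CCC(=C)CO[Si](c1ccccc1)(c1ccccc1)C(C)(C)C | intermediate
23 | (2S,3Z)-8-(TBDPS-oxy)-3-[(TBDPS-oxy)methyl]-7-methylidene-2-(TES-oxy)oct-3-enal (fragment 2) | O=C[C@@H](O[Si](CC)(CC)CC)/C(CO[Si](c1ccccc1)(c1ccccc1)C(C)(C)C)=C\CCC(=C)CO[Si](c1ccccc1)(c1ccccc1)C(C)(C)C | intermediate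
24 | {[(5R)-2-oxo-5-[(1E)-prop-1-en-1-yl]-2,5-dihydrofuran-3-yl]methyl}zinc bromide | Br[Zn]CC1=C[C@@H](/C=C/C)OC1=O | intermediate (not isolated)
25 | (4R,5R)-4-[(1R,2S,3Z)-8-(TBDPS-oxy)-3-[(TBDPS-oxy)methyl]-1-hydroxy-7-methylidene-2-(TES-oxy)oct-3-en-1-yl]-3-methylidene-5-[(1E)-prop-1-en-1-yl]oxolan-2-one | C=C1C(=O)O[C@H](/C=C/C)[C@H]1[C@@H](O)[C@@H](O[Si](CC)(CC)CC)/C(CO[Si](c2ccccc2)(c2ccccc2)C(C)(C)C)=C\CCC(=C)CO[Si](c2ccccc2)(c2ccccc2)C(C)(C)C | intermediate
26 | (2S)-2-methylbutanoate of 25 at the C8 hydroxyl (seco-diene) | C=C1C(=O)O[C@H](/C=C/C)[C@H]1[C@@H](OC(=O)[C@@H](C)CC)[C@@H](O[Si](CC)(CC)CC)/C(CO[Si](c2ccccc2)(c2ccccc2)C(C)(C)C)=C\CCC(=C)CO[Si](c2ccccc2)(c2ccccc2)C(C)(C)C | intermediate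
27 | (3aS,4R,5S,6Z,10E,11aR)-6,10-bis[(TBDPS-oxy)methyl]-3-methylidene-2-oxo-5-(TES-oxy)-2,3,3a,4,5,8,9,11a-octahydrocyclodeca[b]furan-4-yl (2S)-2-methylbutanoate | C=C1C(=O)O[C@@H]2/C=C(/CO[Si](c3ccccc3)(c3ccccc3)C(C)(C)C)CC/C=C(/CO[Si](c3ccccc3)(c3ccccc3)C(C)(C)C)[C@H](O[Si](CC)(CC)CC)[C@H](OC(=O)[C@@H](C)CC)[C@@H]12 | intermediate
28 | (3aS,4R,5S,6Z,10E,11aR)-6,10-bis[(TBDPS-oxy)methyl]-5-hydroxy-3-methylidene-2-oxo-2,3,3a,4,5,8,9,11a-octahydrocyclodeca[b]furan-4-yl (2S)-2-methylbutanoate | C=C1C(=O)O[C@@H]2/C=C(/CO[Si](c3ccccc3)(c3ccccc3)C(C)(C)C)CC/C=C(/CO[Si](c3ccccc3)(c3ccccc3)C(C)(C)C)[C@H](O)[C@H](OC(=O)[C@@H](C)CC)[C@@H]12 | intermediate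
29 | (3aS,4R,5S,6Z,10E,11aR)-5-(acetyloxy)-6,10-bis[(TBDPS-oxy)methyl]-3-methylidene-2-oxo-2,3,3a,4,5,8,9,11a-octahydrocyclodeca[b]furan-4-yl (2S)-2-methylbutanoate | C=C1C(=O)O[C@@H]2/C=C(/CO[Si](c3ccccc3)(c3ccccc3)C(C)(C)C)CC/C=C(/CO[Si](c3ccccc3)(c3ccccc3)C(C)(C)C)[C@H](OC(C)=O)[C@H](OC(=O)[C@@H](C)CC)[C@@H]12 | intermediate
30 | (3aS,4R,5S,6Z,10E,11aR)-5-(acetyloxy)-6,10-bis(hydroxymethyl)-3-methylidene-2-oxo-2,3,3a,4,5,8,9,11a-octahydrocyclodeca[b]furan-4-yl (2S)-2-methylbutanoate | C=C1C(=O)O[C@@H]2/C=C(/CO)CC/C=C(/CO)[C@H](OC(C)=O)[C@H](OC(=O)[C@@H](C)CC)[C@@H]12 | target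

**Step count**
Total: 22 steps. Longest linear sequence: 14 steps (7, 8, 9, 12–22), which is 14/22 of the total. The branches are steps 1–2 and 5–6 (with 3–4 feeding step 5) and steps 10–11.

**Three steps most likely to fail**

Step 19 (macrocyclic ring-closing metathesis). The ruthenium alkylidene formed at C5 could instead close onto the hindered C1=C10 alkene six atoms away (a cyclohexene, with loss of the C1–C4 chain), or the diene could oligomerise.

Step 17 (Barbier coupling). Wurtz-type dimerisation of the allylzinc, partial loss of the TES group or epimerisation of the α-silyloxy aldehyde in the aqueous medium, or eroded Felkin control could lower yield and selectivity. The fallback sets out from 8. Borylation with bis(pinacolato)diboron and Pd2(dba)3 (cat.) in toluene at 50 °C gives the isolable allylboronate F1. Thermal allylboration of 23 in toluene (rt → 40 °C, no water, no metal salts) goes through the same closed six-membered transition state and, after hydrolytic work-up, comes back to the route at 25.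

Step 14 (asymmetric transfer hydrogenation). The ketone sits next to a fully substituted alkenyl carbon, so the rate or the enantiomeric excess may disappoint, and enantiomers cannot be separated at this stage. The fallback sets out from 18. Alkenyllithium 19 (made as in step 13) is added at −78 °C to (R)-2,2-dimethyl-1,3-dioxolane-4-carbaldehyde (from D-mannitol). Felkin–Anh addition favours the anti carbinol F2, which has the required C9 configuration and is separable from its epimer by chromatography. Et3SiOTf/2,6-lutidine gives the triethylsilyl ether F3. Periodic acid (H5IO6) in ethyl acetate at 0 °C hydrolyses the acetonide and cleaves the glycol in one pot, and the route is rejoined at 23.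

**Further compounds**
F1 | step 17 | (5R)-5-[(1E)-prop-1-en-1-yl]-3-[(4,4,5,5-tetramethyl-1,3,2-dioxaborolan-2-yl)methyl]furan-2(5H)-one | CC1(C)OB(CC2=C[C@@H](/C=C/C)OC2=O)OC1(C)C
F2 | step 14 | (1S,2Z)-7-(TBDPS-oxy)-2-[(TBDPS-oxy)methyl]-1-[(4R)-2,2-dimethyl-1,3-dioxolan-4-yl]-6-methylidenehept-2-en-1-ol | CC1(C)OC[C@@H](O1)[C@@H](O)/C(CO[Si](c2ccccc2)(c2ccccc2)C(C)(C)C)=C\CCC(=C)CO[Si](c2ccccc2)(c2ccccc2)C(C)(C)C
F3 | step 14 | triethylsilyl ether of F2 | CC1(C)OC[C@@H](O1)[C@@H](O[Si](CC)(CC)CC)/C(CO[Si](c2ccccc2)(c2ccccc2)C(C)(C)C)=C\CCC(=C)CO[Si](c2ccccc2)(c2ccccc2)C(C)(C)C
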